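**Plan**

1. Retrosynthesis: the two caffeate C–O bonds (O-1 and O-3) are cut last, leading back to (–)-quinide 3,4-acetonide. In that lactone, the ring bond C1–C2 and the lactone C–O bond are traced to one event: the anionic 1,2-shift of a cycloheptane-1,2-dione hemiketal (ring contraction 7 → 6). The cycloheptene precursor is opened at its C=C bond (metathesis), and the two allylic C–C bonds go back to a C5 diepoxide.
2. Enabling feature: C1 is a tertiary α-hydroxy-acid carbon flanked by two CH2 groups, which is the retron of a benzilic-type shift of a 1,2-diketone. Its carboxyl is cis-1,3 to O-5, so the cyclohexane plus O-5 form a 6-oxabicyclo[3.2.1]octan-7-one. This maps onto an 8-oxabicyclo[3.2.1]octane hemiketal of the dione, in which O-5 is the internal nucleophile.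
3. Forward order: D-arabinitol (its C1–C5 become ring carbons C6–C2) → diepoxide → two vinyl groups → metathesis to the seven-membered ring → acetonide/TES → 1,2-dione → fluoride-triggered transannular hemiketalisation and 1,2-shift, which gives the six-membered ring and the γ-lactone together → two acylations → acid hydrolysis.
4. Stereochemistry: C5 and C3 are C2 and C4 of D-arabinitol, and their C–O bonds are never broken. C4 is non-stereogenic until the cis-acetonide picks its partner (either cis closure gives the same compound). C1 is fixed by the O-5 tether during the ring contraction. Both facial isomers of the dihydroxylation converge at the dione.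

Key step: step 9

Remark: positions are numbered as in (–)-quinic acid (C1 carries the carboxyl; O-3 is cis to O-4, O-5 trans to O-4); with this numbering the given SMILES is the 1,3-diester.

**Route**

Step 1
Reactants: 1 D-arabinitol
Product: 2 2,3,4-tri-O-acetyl-1,5-dibromo-1,5-dideoxy-D-arabinitol
Conditions: AcBr (excess), 1,4-dioxane, 0 °C → rt
Reagents that add atoms: acetyl bromide CC(=O)Br
Why: Peracetylation releases HBr and the two primary acetates are exchanged for bromide through 1,2-acetoxonium ions opened at the primary carbon (acetyl bromide bromination of alditols), so the C2–O and C4–O bonds and their configuration are retained.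

Step 2
Reactants: 2 2,3,4-tri-O-acetyl-1,5-dibromo-1,5-dideoxy-D-arabinitol
Product: 3 1,2:4,5-dianhydro-D-arabinitol (bis[(2R)-oxiran-2-yl]methanol)
Conditions: K2CO3 (2.5 equiv), MeOH, 0 °C, short time; filter, concentrate cold
Reagents that add atoms: none
Why: Methanolysis of the acetates frees the 2- and 4-alkoxides, which displace the neighbouring primary bromides (3-exo-tet Williamson closure, as in the dibromohexitol → dianhydrohexitol conversion) without touching a stereogenic C–O bond.

Step 3
Reactants: 3 1,2:4,5-dianhydro-D-arabinitol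
Product: 4 (4R,6R)-nona-1,8-diene-4,5,6-triol
Conditions: CH2=CHMgBr (5 equiv), CuI (0.2 equiv), THF, –40 → 0 °C; aq NH4Cl
Reagents that add atoms: vinylmagnesium bromide C=C[Mg]Br
Why: Copper-catalysed Grignard opening of both terminal epoxides by SN2 attack at the CH2 carbons, with the free hydroxyl carried as its magnesium alkoxide, should form both allylic C–C bonds in one two-directional operation without touching a stereocentre.

Step 4
Reactants: 4 (4R,6R)-nona-1,8-diene-4,5,6-triol
Product: 5 (1R,3R)-cyclohept-5-ene-1,2,3-triol
Conditions: Grubbs second-generation catalyst (3 mol %), CH2Cl2 (5 mM), 40 °C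
Reagents that add atoms: none
Why: Ring-closing metathesis of a 1,8-diene to a cycloheptene tolerates free homoallylic hydroxyls and is driven by loss of ethene.

Step 5
Reactants: 5 (1R,3R)-cyclohept-5-ene-1,2,3-triol
Product: 6 (1R,2S,3R)-1,2-O-isopropylidenecyclohept-5-ene-1,2,3-triol (cis-fused acetonide; free 3-OH trans to O-2)
Conditions: Me2C(OMe)2 (1.5 equiv), PPTS (5 mol %), acetone, 0 °C → rt
Reagents that add atoms: 2,2-dimethoxypropane COC(C)(C)OC
Why: Transketalisation bridges only a cis-vicinal pair on the ring, and because C2 of the triol is non-stereogenic both possible cis closures give the same compound, so exactly one hydroxyl stays free and trans to the acetonide.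

Step 6
Reactants: 6 (1R,2S,3R)-1,2-O-isopropylidenecyclohept-5-ene-1,2,3-triol
Product: 7 3-O-triethylsilyl ether of 6 (configuration unchanged)
Conditions: TESCl (1.2 equiv), imidazole (2 equiv), CH2Cl2, 0 °C
Reagents that add atoms: chlorotriethylsilane CC[Si](Cl)(CC)CC
Why: Standard silylation of the only free secondary hydroxyl masks it during the oxidations and allows its release as an alkoxide by fluoride.

Step 7
Reactants: 7 3-O-triethylsilyl ether of 6
Product: 8 cis-5,6-diol of 7 (4-O-triethylsilyl-5,6-O-isopropylidene-cycloheptane-1,2,4,5,6-pentol with a cis-1,2-diol; both facial isomers are carried on together)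
Conditions: OsO4 (2 mol %), NMO (1.5 equiv), acetone/H2O, rt
Reagents that add atoms: N-methylmorpholine N-oxide C[N+]1([O-])CCOCC1; water O
Why: Upjohn syn-dihydroxylation of the cis-alkene; its facial selectivity is irrelevant because both new carbinol centres become carbonyls in step 8.

Step 8
Reactants: 8 cis-5,6-diol of 7
Product: 9 (4R,5R,6R)-5,6-O-isopropylidene-4-(triethylsilyloxy)cycloheptane-1,2-dione (4-OTES trans to the cis-acetonide)
Conditions: DMSO (6 equiv), TFAA (4.5 equiv), CH2Cl2, –78 °C; Et3N, –78 → –30 °C; pH 7 buffer
Reagents that add atoms: none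
Why: Activated-DMSO (Swern-type) double oxidation converts a vic-diol into the α-diketone without C–C cleavage, and the cold amine treatment with a buffered quench limits enolisation of the β-oxygenated dione.

Step 9
Reactants: 9 (4R,5R,6R)-5,6-O-isopropylidene-4-(triethylsilyloxy)cycloheptane-1,2-dione
Product: 13 3,4-O-isopropylidene-1,5-quinide, via ring-opened C4 alkoxide 10 (not isolated), via bridged hemiketal alkoxide 11 (not isolated), via quinide acetonide 1-alkoxide 12 (not isolated)
Conditions: TBAF (1.1 equiv, dried), THF, –78 → 0 °C; then AcOH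
Reagents that add atoms: none
Why: Proposed new method: fluoride cleaves the Si–O bond and the liberated C4 alkoxide adds across the ring to the C1 carbonyl (5-exo-trig; attack at C2 would give an oxetane), forming an 8-oxabicyclo[3.2.1]octane hemiketal alkoxide whose C1–C7 bond lies parallel to the π* orbital of the adjacent C2 ketone. A suprafacial anionic 1,2-shift of C7 from C1 to C2 then contracts the carbocycle from seven to six atoms and turns C1 into an ester carbonyl, so the five-membered oxa-ring of the hemiketal is kept as the γ-lactone; the closest known reaction type is the alkoxide-induced benzilic ester rearrangement of cyclic 1,2-diones, here run with a transannular alkoxide instead of an external one. The only new stereocentre, the quaternary C1 of the quinide, is set by the tether: the carboxyl carbon stays bonded to O-5 throughout and must end cis-1,3 to the C5–O bond, which with C5 taken from D-arabinitol is the natural configuration. The step needs the 1,2-shift to beat enolisation with β-elimination of an oxygen (the path towards tropolones) and retro-aldol opening; the bridged hemiketal removes the C1 carbonyl, holds the C4–O bond orthogonal to a C2 enolate and makes the shift irreversible by trading a strained α-dicarbonyl for a lactone. No choice between the two oxygenated flanks arises because the other two oxygens are locked in the acetonide.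

Step 10
Reactants: 14 caffeic acid
Product: 15 (E)-3-(3,4-diacetoxyphenyl)acrylic acid (3,4-di-O-acetylcaffeic acid)
Conditions: Ac2O (3 equiv), pyridine, rt; aqueous acidic work-up
Reagents that add atoms: acetic anhydride CC(=O)OC(C)=O
Why: Standard O-acetylation of the catechol, with any mixed anhydride at the carboxyl hydrolysed on work-up.

Step 11
Reactants: 15 (E)-3-(3,4-diacetoxyphenyl)acrylic acid
Product: 16 (E)-3-(3,4-diacetoxyphenyl)acryloyl chloride
Conditions: (COCl)2 (1.5 equiv), DMF (cat.), CH2Cl2, 0 °C → rt; evaporate
Reagents that add atoms: oxalyl chloride O=C(Cl)C(=O)Cl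
Why: Vilsmeier-type acid chloride formation under neutral conditions leaves the aryl acetates and the E-alkene intact.

Step 12
Reactants: 13 3,4-O-isopropylidene-1,5-quinide; 16 (E)-3-(3,4-diacetoxyphenyl)acryloyl chloride
Product: 17 1-O-(3,4-di-O-acetylcaffeoyl)-3,4-O-isopropylidene-1,5-quinide
Conditions: 16 (2 equiv), DMAP (0.5 equiv), pyridine, CH2Cl2, rt
Reagents that add atoms: none
Why: DMAP-catalysed acylation through the acylpyridinium ion esterifies the tertiary α-hydroxy lactone, which is the only free hydroxyl.

Step 13
Reactants: 17 1-O-(3,4-di-O-acetylcaffeoyl)-3,4-O-isopropylidene-1,5-quinide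
Product: 18 1-O-(3,4-di-O-acetylcaffeoyl)-1,5-quinide (free equatorial 3-OH and axial 4-OH)
Conditions: TFA/H2O (9:1), 0 °C → rt, short time
Reagents that add atoms: none
Why: Acid hydrolysis of the isopropylidene ketal, which the γ-lactone, the aryl acetates and the tertiary ester (no stabilised cation next to the lactone carbonyl) should survive on brief exposure.

Step 14
Reactants: 18 1-O-(3,4-di-O-acetylcaffeoyl)-1,5-quinide; 16 (E)-3-(3,4-diacetoxyphenyl)acryloyl chloride
Product: 19 1,3-di-O-(3,4-di-O-acetylcaffeoyl)-1,5-quinide
Conditions: 16 (1.05 equiv, slow addition), pyridine, CH2Cl2, –30 → 0 °C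
Reagents that add atoms: none
Why: Kinetic acylation should select the less hindered equatorial 3-OH over the axial 4-OH, in line with the known 3-O-selective silylation of quinide.

Step 15
Reactants: 19 1,3-di-O-(3,4-di-O-acetylcaffeoyl)-1,5-quinide
Product: 20 1,3-di-O-caffeoylquinic acid
Conditions: 2 M aq HCl/THF (1:3), rt, several days
Reagents that add atoms: water O
Why: Acid-catalysed acyl-oxygen hydrolysis should cleave the four aryl acetates and the strained bicyclic lactone while the two alkyl cinnamates, the slowest esters, persist, and acid rather than base suppresses 3 → 4 acyl migration.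

**Compound list**

1 | D-arabinitol, (2R,4R)-pentane-1,2,3,4,5-pentol | OC[C@@H](O)C(O)[C@H](O)CO | starting material
2 | 2,3,4-tri-O-acetyl-1,5-dibromo-1,5-dideoxy-D-arabinitol | BrC[C@@H](OC(C)=O)C(OC(C)=O)[C@H](OC(C)=O)CBr | intermediate
3 | 1,2:4,5-dianhydro-D-arabinitol, bis[(2R)-oxiran-2-yl]methanol | OC([C@H]1CO1)[C@H]1CO1 | intermediate
4 | (4R,6R)-nona-1,8-diene-4,5,6-triol | C=CC[C@@H](O)C(O)[C@H](O)CC=C | intermediate
5 | (1R,3R)-cyclohept-5-ene-1,2,3-triol | O[C@@H]1CC=CC[C@@H](O)C1O | intermediate
6 | (1R,2S,3R)-1,2-O-isopropylidenecyclohept-5-ene-1,2,3-triol | O[C@@H]1CC=CC[C@H]2OC(C)(C)O[C@@H]12 | intermediate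
7 | 3-O-triethylsilyl ether of 6 | CC[Si](CC)(CC)O[C@@H]1CC=CC[C@H]2OC(C)(C)O[C@@H]12 | intermediate
8 | cis-5,6-diol of 7 (one of the two cis facial isomers drawn; both are used) | CC[Si](CC)(CC)O[C@@H]1C[C@@H](O)[C@@H](O)C[C@H]2OC(C)(C)O[C@@H]12 | intermediate
9 | (4R,5R,6R)-5,6-O-isopropylidene-4-(triethylsilyloxy)cycloheptane-1,2-dione | CC[Si](CC)(CC)O[C@@H]1CC(=O)C(=O)C[C@H]2OC(C)(C)O[C@@H]12 | intermediate
10 | ring-opened C4 alkoxide of 4-hydroxy-5,6-O-isopropylidenecycloheptane-1,2-dione, tetrabutylammonium salt (configuration as in 9) | [O-][C@@H]1CC(=O)C(=O)C[C@H]2OC(C)(C)O[C@@H]12.CCCC[N+](CCCC)(CCCC)CCCC | intermediate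
11 | bridged hemiketal alkoxide, 3,4-(isopropylidenedioxy)-7-oxo-8-oxabicyclo[3.2.1]octan-1-olate, tetrabutylammonium salt (acetonide anti to the oxygen bridge) | O=C1C[C@H]2O[C@]1([O-])C[C@H]3OC(C)(C)O[C@@H]23.CCCC[N+](CCCC)(CCCC)CCCC | intermediate
12 | 1-alkoxide of 3,4-O-isopropylidene-1,5-quinide, tetrabutylammonium salt | O=C1O[C@@H]2C[C@@]1([O-])C[C@H]3OC(C)(C)O[C@@H]23.CCCC[N+](CCCC)(CCCC)CCCC | intermediate
13 | 3,4-O-isopropylidene-1,5-quinide (1,5-lactone of (–)-quinic acid 3,4-acetonide; free tertiary 1-OH) | O=C1O[C@@H]2C[C@@]1(O)C[C@H]3OC(C)(C)O[C@@H]23 | intermediate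
14 | caffeic acid | O=C(O)/C=C/c1ccc(O)c(O)c1 | starting material
15 | (E)-3-(3,4-diacetoxyphenyl)acrylic acid | O=C(O)/C=C/c1ccc(OC(C)=O)c(OC(C)=O)c1 | intermediate
16 | (E)-3-(3,4-diacetoxyphenyl)acryloyl chloride | O=C(Cl)/C=C/c1ccc(OC(C)=O)c(OC(C)=O)c1 | intermediate
17 | 1-O-(3,4-di-O-acetylcaffeoyl)-3,4-O-isopropylidene-1,5-quinide | O=C1O[C@@H]2C[C@@]1(OC(=O)/C=C/c3ccc(OC(C)=O)c(OC(C)=O)c3)C[C@H]3OC(C)(C)O[C@@H]23 | intermediate
18 | 1-O-(3,4-di-O-acetylcaffeoyl)-1,5-quinide | O=C1O[C@@H]2C[C@@]1(OC(=O)/C=C/c3ccc(OC(C)=O)c(OC(C)=O)c3)C[C@@H](O)[C@H]2O | intermediate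
19 | 1,3-di-O-(3,4-di-O-acetylcaffeoyl)-1,5-quinide | O=C1O[C@@H]2C[C@@]1(OC(=O)/C=C/c3ccc(OC(C)=O)c(OC(C)=O)c3)C[C@@H](OC(=O)/C=C/c3ccc(OC(C)=O)c(OC(C)=O)c3)[C@H]2O | intermediate
20 | 1,3-di-O-caffeoylquinic acid | O=C(/C=C/c1ccc(O)c(O)c1)O[C@@H]1C[C@@](OC(=O)/C=C/c2ccc(O)c(O)c2)(C(=O)O)C[C@@H](O)[C@@H]1O | target

**Step count and risks**

Total steps: 15. Longest linear sequence: 13 (steps 1–9 and 12–15); steps 10–11 form the acyl chloride branch.

Steps most likely to fail:

1. Step 9. After desilylation, enolisation with β-elimination of an oxygen, or retro-aldol opening of the hydroxy-dione, may outrun the transannular 1,2-shift, or the hemiketal alkoxide may not rearrange at a temperature the dione tolerates. Fallback with known chemistry, setting out from 9 and returning at 13: desilylation under buffered acidic conditions (HF·pyridine, THF/pyridine, 0 °C) should give the neutral bridged hemiketal F1. Classical hydroxide benzilic acid rearrangement (Ba(OH)2 or KOH, H2O/dioxane, then acidification to about pH 4) should convert it into 3,4-O-isopropylidenequinic acid F2, possibly with its C1 epimer. Relactonisation (cat. TsOH, 2,2-dimethoxypropane/acetone, reflux) closes only the acid whose carboxyl is cis to 5-OH and gives 13; an epimeric acid cannot lactonise and is removed by bicarbonate extraction.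

2. Step 14. Discrimination between the equatorial 3-OH and the axial 4-OH may be insufficient, with double acylation or 3 → 4 acyl migration. Fallback, from 18 back to 19: 18 is heated with Bu2SnO in toluene with removal of water to give the 3,4-O-dibutylstannylene acetal F3, which is treated with 16 at 0 °C. Tin acetals of cis-diols direct acylation to the equatorial oxygen, so 19 should form after aqueous work-up.

3. Step 8. Amine-induced enolisation of the forming α-diketone with β-elimination of triethylsilanol, or over-oxidation, may erode the dione. Fallback, from 7 directly to 9: the alkene is oxidised to the α-diketone with KMnO4 in acetic anhydride at –10 to 0 °C (reductive bisulfite work-up). This bypasses diol 8 and any amine base and makes no new compound.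

**Further compounds**

F1 | step 9 | neutral bridged hemiketal, 1-hydroxy-3,4-(isopropylidenedioxy)-8-oxabicyclo[3.2.1]octan-7-one | O=C1C[C@H]2O[C@]1(O)C[C@H]3OC(C)(C)O[C@@H]23
F2 | step 9 | 3,4-O-isopropylidenequinic acid | O=C(O)[C@@]1(O)C[C@@H](O)[C@@H]2OC(C)(C)O[C@@H]2C1
F3 | step 14 | 3,4-O-dibutylstannylene acetal of 18 | O=C1O[C@@H]2C[C@@]1(OC(=O)/C=C/c3ccc(OC(C)=O)c(OC(C)=O)c3)C[C@H]3O[Sn](CCCC)(CCCC)O[C@@H]23
F0 | step 8 | none | none
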